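**Plan**
1. Retrosynthesis opens the dihydrofuran (ring D) at C3a'–C3' and C7a'–O1', which leaves 4'-iodoisoflavone 5 and (R)-epoxide 11. The pyranone (ring C) is then cut at O1–C2, C2–C3 and C4–C4a back to phloroglucinol 1 and 4-iodophenylacetic acid 2.
2. Enabling feature: in ring D, O1' and the C3' methylene sit on neighbouring carbons C7a' and C3a' of benzene ring B, and the chromone is on C5', para to O1'. A 3-(4-iodophenyl)chromone therefore offers C7a' as the iodinated carbon, flanked by two identical ortho C–H bonds.
3. Forward: ring C is built on ring A in one pot (C-acylation, formylative closure) and O5/O7 are benzylated. The epoxide is made in five steps. Ring D is closed last on ring B by palladium/norbornene annulation, and one hydrogenolysis frees all three hydroxyls.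
4. Stereochemistry: C2' (R) is the stereocentre of methyl (R)-glycerate acetonide 6. Its C–O bond is never broken, so the configuration is carried through unchanged.
5. The tertiary oxygen is masked as a 4-methoxybenzyl ether, which cannot migrate to a neighbouring alkoxide and leaves together with the benzyl ethers.

Key step: step 8

Remark: the single stereocentre of the target, C2', is read from the SMILES as (R); unprimed locants refer to the chromone (rings A and C), primed ones to the dihydrobenzofuran (rings B and D).

Step 1
Reactants: 1 phloroglucinol; 2 2-(4-iodophenyl)acetic acid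
Product: 4 5,7-dihydroxy-3-(4-iodophenyl)-4H-chromen-4-one, via deoxybenzoin 3 (not isolated)
Conditions: BF3·OEt2 (neat), 85 °C; then DMF, MsCl, 70 °C; aqueous work-up
Reagents that add atoms: N,N-dimethylformamide, CN(C)C=O
Why: BF3-promoted Friedel–Crafts C-acylation of the symmetrical triol should give deoxybenzoin 3, whose benzylic carbon is formylated by the Vilsmeier-type reagent from DMF and MsCl, so that attack of either equivalent ortho hydroxyl and loss of dimethylamine close ring C (one-pot deoxybenzoin route to isoflavones), the aryl iodide being inert throughout.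

Step 2
Reactants: 4 5,7-dihydroxy-3-(4-iodophenyl)-4H-chromen-4-one
Product: 5 5,7-bis(benzyloxy)-3-(4-iodophenyl)-4H-chromen-4-one
Conditions: BnBr (3 equiv), K2CO3, Bu4NI (cat.), DMF, 70 °C
Reagents that add atoms: benzyl bromide, BrCc1ccccc1
Why: Williamson etherification, in which the acidic 7-OH reacts first and the hydrogen-bonded 5-OH is driven to completion by excess bromide, iodide catalysis and heat, should remove both phenolic protons ahead of the base-mediated key step.

Step 3
Reactants: 6 methyl (4R)-2,2-dimethyl-1,3-dioxolane-4-carboxylate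
Product: 7 2-[(4R)-2,2-dimethyl-1,3-dioxolan-4-yl]propan-2-ol
Conditions: MeMgBr (3 equiv), THF, 0 °C to rt; aq. NH4Cl
Reagents that add atoms: methylmagnesium bromide, C[Mg]Br
Why: Twofold Grignard addition to the ester gives the tertiary carbinol without touching the dioxolane stereocentre, which keeps the (R) configuration of the chiral-pool ester.

Step 4
Reactants: 7 2-[(4R)-2,2-dimethyl-1,3-dioxolan-4-yl]propan-2-ol
Product: 8 (4R)-4-{2-[(4-methoxybenzyl)oxy]propan-2-yl}-2,2-dimethyl-1,3-dioxolane
Conditions: NaH, 4-methoxybenzyl chloride, Bu4NI (cat.), DMF, 0 °C to rt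
Reagents that add atoms: 4-methoxybenzyl chloride, COc1ccc(CCl)cc1
Why: Williamson etherification of the tertiary sodium alkoxide with the benzylic iodide formed in situ installs an ether that cannot migrate between oxygens, blocks Payne rearrangement of the later epoxy alcohol and is cleaved by the same hydrogenolysis as the benzyl ethers.

Step 5
Reactants: 8 (4R)-4-{2-[(4-methoxybenzyl)oxy]propan-2-yl}-2,2-dimethyl-1,3-dioxolane
Product: 9 (2R)-3-[(4-methoxybenzyl)oxy]-3-methylbutane-1,2-diol
Conditions: AcOH–H2O (4:1), rt to 40 °C
Reagents that add atoms: none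
Why: Acid-catalysed hydrolysis of the terminal isopropylidene ketal should free the 1,2-diol, while the 4-methoxybenzyl ether, which needs a much stronger acid, stays in place.

Step 6
Reactants: 9 (2R)-3-[(4-methoxybenzyl)oxy]-3-methylbutane-1,2-diol
Product: 10 (2R)-2-hydroxy-3-[(4-methoxybenzyl)oxy]-3-methylbutyl 4-methylbenzenesulfonate
Conditions: TsCl (1.05 equiv), Et3N, Bu2SnO (2 mol%), CH2Cl2, 0 °C to rt
Reagents that add atoms: 4-methylbenzenesulfonyl chloride, Cc1ccc(cc1)S(Cl)(=O)=O
Why: Tin-acetal-catalysed regioselective sulfonylation should tosylate only the primary hydroxyl, the secondary one being shielded by the adjacent quaternary carbon.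

Step 7
Reactants: 10 (2R)-2-hydroxy-3-[(4-methoxybenzyl)oxy]-3-methylbutyl 4-methylbenzenesulfonate
Product: 11 (2R)-2-{2-[(4-methoxybenzyl)oxy]propan-2-yl}oxirane
Conditions: K2CO3, MeOH, 0 °C to rt
Reagents that add atoms: none
Why: Intramolecular Williamson displacement (3-exo-tet) of the primary tosylate by the secondary alkoxide closes the oxirane without breaking the C–O bond at the stereocentre, so the (R) configuration is retained.

Step 8
Reactants: 5 5,7-bis(benzyloxy)-3-(4-iodophenyl)-4H-chromen-4-one; 11 (2R)-2-{2-[(4-methoxybenzyl)oxy]propan-2-yl}oxirane (2 equiv)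
Product: 12 5,7-bis(benzyloxy)-3-[(2R)-2-{2-[(4-methoxybenzyl)oxy]propan-2-yl}-2,3-dihydro-1-benzofuran-5-yl]-4H-chromen-4-one
Conditions: Pd(OAc)2 (10 mol%), XPhos (20 mol%), 1-butylbicyclo[2.2.1]hept-2-ene (bridgehead-substituted norbornene, 1 equiv), Cs2CO3 (1.5 equiv), DMF, 100 °C
Reagents that add atoms: none
Why: Zerovalent palladium inserts into the C–I bond of 5, the arylpalladium adds across the norbornene and palladates one of the two equivalent ortho C–H bonds (C3a'), and the resulting electron-rich aryl–norbornyl palladacycle of divalent palladium opens epoxide 11 at its CH2 by SN2-type oxidative addition, after which C–C reductive elimination from tetravalent palladium forms C3a'–C3'. β-Carbon elimination then releases the norbornene, and the remaining aryl–palladium alkoxide forms C7a'–O1' by C–O reductive elimination, regenerating zerovalent palladium. The closest known reaction type is the Catellani-type palladium/norbornene annulation of aryl iodides with epoxides to 2,3-dihydrobenzofurans, run here with a bridgehead-substituted norbornene of the kind used for single ortho functionalisation of aryl iodides that lack an ortho substituent. Ring D closes by ipso C(aryl)–O reductive elimination from a six-membered oxapalladacycle, that is, as a five-membered ring formed on the metal and not by nucleophilic cyclisation. No new stereocentre arises: the C2'–O bond of 11 is never broken, so its (R) configuration is transferred unchanged. The step needs attack at CH2 and not at the carbinol carbon, secured by the quaternary carbon flanking the latter, and one ortho alkylation instead of two, secured by the bridgehead butyl group that forces norbornene extrusion after the first alkylation, while the para chromone makes both ortho sites identical and the non-migrating 4-methoxybenzyl ether keeps the released alkoxide from being diverted.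

Step 9
Reactants: 12 5,7-bis(benzyloxy)-3-[(2R)-2-{2-[(4-methoxybenzyl)oxy]propan-2-yl}-2,3-dihydro-1-benzofuran-5-yl]-4H-chromen-4-one
Product: 13 5,7-dihydroxy-3-[(2R)-2-(2-hydroxypropan-2-yl)-2,3-dihydro-1-benzofuran-5-yl]-4H-chromen-4-one
Conditions: H2 (1 atm), 10% Pd/C, EtOAc–MeOH (1:1), rt
Reagents that add atoms: none
Why: Catalytic hydrogenolysis cleaves the three benzylic C–O bonds (two benzyl aryl ethers, one 4-methoxybenzyl alkyl ether), while the non-benzylic ring C–O bonds, the trisubstituted C2–C3 double bond of the chromone and the C2' stereocentre are expected to survive if the reaction is stopped once debenzylation is complete.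

**Compound list**
1 | phloroglucinol (benzene-1,3,5-triol) | Oc1cc(O)cc(O)c1 | starting material
2 | 2-(4-iodophenyl)acetic acid | OC(=O)Cc1ccc(I)cc1 | starting material
3 | 2-(4-iodophenyl)-1-(2,4,6-trihydroxyphenyl)ethan-1-one (deoxybenzoin) | O=C(Cc1ccc(I)cc1)c1c(O)cc(O)cc1O | intermediate
4 | 5,7-dihydroxy-3-(4-iodophenyl)-4H-chromen-4-one | Ic1ccc(-c2coc3cc(O)cc(O)c3c2=O)cc1 | intermediate
5 | 5,7-bis(benzyloxy)-3-(4-iodophenyl)-4H-chromen-4-one | Ic1ccc(-c2coc3cc(OCc4ccccc4)cc(OCc4ccccc4)c3c2=O)cc1 | intermediate
6 | methyl (4R)-2,2-dimethyl-1,3-dioxolane-4-carboxylate | COC(=O)[C@H]1COC(C)(C)O1 | starting material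
7 | 2-[(4R)-2,2-dimethyl-1,3-dioxolan-4-yl]propan-2-ol | CC(C)(O)[C@H]1COC(C)(C)O1 | intermediate
8 | (4R)-4-{2-[(4-methoxybenzyl)oxy]propan-2-yl}-2,2-dimethyl-1,3-dioxolane | CC(C)(OCc1ccc(OC)cc1)[C@H]1COC(C)(C)O1 | intermediate
9 | (2R)-3-[(4-methoxybenzyl)oxy]-3-methylbutane-1,2-diol | CC(C)(OCc1ccc(OC)cc1)[C@H](O)CO | intermediate
10 | (2R)-2-hydroxy-3-[(4-methoxybenzyl)oxy]-3-methylbutyl 4-methylbenzenesulfonate | CC(C)(OCc1ccc(OC)cc1)[C@H](O)COS(=O)(=O)c1ccc(C)cc1 | intermediate
11 | (2R)-2-{2-[(4-methoxybenzyl)oxy]propan-2-yl}oxirane | CC(C)(OCc1ccc(OC)cc1)[C@H]1CO1 | intermediate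
12 | 5,7-bis(benzyloxy)-3-[(2R)-2-{2-[(4-methoxybenzyl)oxy]propan-2-yl}-2,3-dihydro-1-benzofuran-5-yl]-4H-chromen-4-one | CC(C)(OCc1ccc(OC)cc1)[C@H]1Cc2cc(-c3coc4cc(OCc5ccccc5)cc(OCc5ccccc5)c4c3=O)ccc2O1 | intermediate
13 | 5,7-dihydroxy-3-[(2R)-2-(2-hydroxypropan-2-yl)-2,3-dihydro-1-benzofuran-5-yl]-4H-chromen-4-one | CC(C)(O)[C@H]1Cc2cc(-c3coc4cc(O)cc(O)c4c3=O)ccc2O1 | target

**Count**
Total step count: 9. Longest linear sequence: 7 steps (steps 3 to 9, from 6).

**Steps most likely to fail**

Step 8. Three things may go wrong. The norbornene may fail to leave after the first alkylation, so that a second ortho alkylation or benzocyclobutene formation takes over. Oxidative addition of the hindered epoxide may be too slow. The palladium alkoxide may undergo β-hydride elimination before C–O reductive elimination. The fallback forms the same two bonds one after the other by known reactions; it sets out from 5 and 11 and comes back at 12. Miyaura borylation of 5 (B2pin2, PdCl2(dppf), KOAc, dioxane, 85 °C) would give 5,7-bis(benzyloxy)-3-[4-(4,4,5,5-tetramethyl-1,3,2-dioxaborolan-2-yl)phenyl]-4H-chromen-4-one F1. Separately, iodine–magnesium exchange on commercial 1-bromo-4-chloro-2-iodobenzene (Brc1ccc(Cl)cc1I; iPrMgCl·LiCl, THF, −40 °C) followed by CuI-catalysed opening of 11 at its CH2 would give (2R)-1-(2-bromo-5-chlorophenyl)-3-[(4-methoxybenzyl)oxy]-3-methylbutan-2-ol F2, which carries C3a'–C3'. Copper-catalysed intramolecular O-arylation at the C–Br bond (CuI, 3,4,7,8-tetramethyl-1,10-phenanthroline, Cs2CO3, toluene, 110 °C) would then form C7a'–O1' and give (2R)-5-chloro-2-{2-[(4-methoxybenzyl)oxy]propan-2-yl}-2,3-dihydro-1-benzofuran F3, again without touching the C2'–O bond. Suzuki–Miyaura coupling of F3 with F1 (Pd(OAc)2, SPhos, K3PO4, toluene–H2O, 90 °C) returns to 12.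

Step 9. Cleavage of the hindered tertiary 4-methoxybenzyl ether may lag behind the aryl benzyl ethers, and the longer exposure to hydrogen may saturate the C2–C3 double bond of the chromone. The fallback separates the two events; it sets out from 12 and comes back at 13. Oxidative removal of the 4-methoxybenzyl group (DDQ, CH2Cl2–pH 7 buffer, 0 °C to rt) would give 5,7-bis(benzyloxy)-3-[(2R)-2-(2-hydroxypropan-2-yl)-2,3-dihydro-1-benzofuran-5-yl]-4H-chromen-4-one F4. A short hydrogenolysis of the two fast-reacting aryl benzyl ethers alone (H2, Pd/C, EtOAc, rt) then gives 13.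

Step 2. O-Alkylation of the hydrogen-bonded 5-OH may stay incomplete, or the forcing conditions may cause C-benzylation of the electron-rich ring A. The fallback protects before ring C exists; it sets out from 3 (the one-pot of step 1 is stopped after the acylation and 3 is isolated) and comes back at 5. Partial benzylation (BnBr 2.1 equiv, K2CO3, acetone, reflux) alkylates the para hydroxyl and one ortho hydroxyl and would give 1-[2,4-bis(benzyloxy)-6-hydroxyphenyl]-2-(4-iodophenyl)ethan-1-one F5. The remaining chelated hydroxyl is then used up in the ring closure with N,N-dimethylformamide dimethyl acetal (toluene, 100 °C), which gives 5 directly.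

**Further compounds**
F1 | step 8 | 5,7-bis(benzyloxy)-3-[4-(4,4,5,5-tetramethyl-1,3,2-dioxaborolan-2-yl)phenyl]-4H-chromen-4-one | CC1(C)OB(OC1(C)C)c1ccc(-c2coc3cc(OCc4ccccc4)cc(OCc4ccccc4)c3c2=O)cc1
F2 | step 8 | (2R)-1-(2-bromo-5-chlorophenyl)-3-[(4-methoxybenzyl)oxy]-3-methylbutan-2-ol | CC(C)(OCc1ccc(OC)cc1)[C@H](O)Cc1cc(Cl)ccc1Br
F3 | step 8 | (2R)-5-chloro-2-{2-[(4-methoxybenzyl)oxy]propan-2-yl}-2,3-dihydro-1-benzofuran | CC(C)(OCc1ccc(OC)cc1)[C@H]1Cc2cc(Cl)ccc2O1
F4 | step 9 | 5,7-bis(benzyloxy)-3-[(2R)-2-(2-hydroxypropan-2-yl)-2,3-dihydro-1-benzofuran-5-yl]-4H-chromen-4-one | CC(C)(O)[C@H]1Cc2cc(-c3coc4cc(OCc5ccccc5)cc(OCc5ccccc5)c4c3=O)ccc2O1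
F5 | step 2 | 1-[2,4-bis(benzyloxy)-6-hydroxyphenyl]-2-(4-iodophenyl)ethan-1-one | O=C(Cc1ccc(I)cc1)c1c(O)cc(OCc2ccccc2)cc1OCc1ccccc1
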